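(The readings are simulated with constants of no real substance; the scatter is artificial.)

The height of a peak is easily taken for all the Tgt2 a flask has made, but Tgt2 disappears while it forms.

| setting | ochre | grey | flask |
|---|---|---|---|
| Sbt | 0.10 M | 0.10 M | 0.10 M |
| Rgt | 0.90 equiv | 0.60 equiv | 0.900 equiv |
| Sbt2 | 5 equiv | 5 equiv | 5.00 equiv |
| remark | the very flask that is asked about, followed so far | run made earlier |  |
| time |  |  | 20 h |

- ochre (time / h: Tgt2 / %): 0.100: 22.8; 0.200: 31.3; 0.417: 35.1; 1.00: 26.7; 2.00: 12.4; 4.00: 1.9
- grey (time / h: Tgt2 / %): 0.200: 21.9; 0.500: 24.5; 1.33: 14.0; 3.00: 3.4; 8.00: 0.1; 20.0: 0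

(each reading ± 0.3 percentage points)

- the best time, 20 h at the latest, for Tgt2
- the amount of Tgt2, in percent of the Sbt charged, at that time

- the earlier runs were read with a standard deviation of 0.3 percentage points

In the ochre run, Tgt2 falls from 26.7% at 1.00 h to 1.9% at 4.00 h. Read as a first-order loss, this gives a constant of 0.881 h⁻¹, or a half-life of 0.787 h, much shorter than the 20 h allowed, so the best time should lie early, near the ochre reading of 35.1% at 0.417 h. The loss rate at any moment is this constant times the Tgt2 present, so the constant times the area under the curve gives the Tgt2 lost. Once the curve has returned to zero, that is also the Tgt2 made, and time has dropped out. For ochre this reckoning gives 57.3% of the Sbt charged, more than that reading. With Rgt taken as the limiting reagent, the Rgt share is the Tgt2 made divided by the Rgt charged: 63.7% in ochre. The grey run, with the same constant, gives 63.9%, about the same, with Sbt2 at 5 equiv in both runs.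

The forecast puts the best at 35.2% after 0.42 h, holding that “Rgt therefore limits the yield”.

The flask gives 35.2% after 0.406 h, and the forecast stands within its margin.

    Sbt + Rgt → Tgt2 (k = 0.761 M⁻¹ min⁻¹)
    Sbt2 + Rgt → Sid (k = 0.231 M⁻¹ min⁻¹)
    Tgt2 → Sid2 (k = 0.0149 min⁻¹)
    2 Sbt2 → Tgt (k = 0.356 M⁻¹ min⁻¹)

By 20.0 h the flask holds 0% of Tgt2 and 55.7% of Sid2, which counts the Tgt2 made. Its Rgt share is therefore 61.9%, close to the 63.7% reckoned from the ochre readings.

The share was read at 5 equiv of Sbt2. Carried to the neighbour with 20.0 equiv of Sbt2, it gives 57.3% of Tgt2 made. The computed neighbour holds 40.5% of Sid2 at 20.0 h, a share of 45.0%, less than the share carried over, and peaks at 26.6%.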